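## Analysis of the target

Compound 23 is a 1H-isochromen-1-one (isocoumarin): benzo ring A (C4a, C5, C6, C7, C8, C8a) is fused to pyranone ring C (C1, O2, C3, C4, C4a, C8a) and carries a free hydroxyl on C6 and, on C8, an ether oxygen to ring B, while C3 of ring C bears a pentyl chain. Ring B (C1' to C6') is a pentasubstituted benzene with the ether oxygen on C1', a hydroxyl on C2', a methoxy group on C4' and a pentyl chain on C6', that is, the skeleton of olivetol 1 with one further oxygen on C1'. There is no stereocentre and no double bond whose geometry must be set, so the task is one of regiochemistry and of telling four phenolic oxygens apart. The sensitive parts are the enol lactone of ring C, which hydroxide or alkoxide opens and whose C3=C4 bond can be hydrogenated, and ring B, which with oxygen on C1', C2' and C4' oxidises easily once its phenols are free. The hard bond is the diaryl ether: C8 lies peri to the lactone carbonyl and C1' is flanked by the C2' oxygen and the C6' pentyl group, so any aryl–oxygen coupling would have to join two doubly ortho-substituted carbons. The strategy rests on ring A being a resorcylate: oxygens on C6 and C8 meta to each other, the carbonyl carbon C1 on C8a next to C8, and a carbon substituent on C4a. That is the pattern a 1,3-dioxygenated cyclohexa-1,3-diene gives with a 2-alkynoate when the adduct loses its CH2–CH2 bridge, so the C8 oxygen can arrive as a vinylogous aryl ester and the diaryl ether never has to be made by coupling.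

## Retrosynthetic reasoning

**Protecting groups.** The two free phenols of 23 are traced back through 22 to 21, with a benzyl ether on the C2' oxygen and a silyl ether on the C6 oxygen. Benzyl is chosen because it must survive a strong amide base, 160 °C and an acidic, π-acid-catalysed cyclisation, and can then be cut by a Lewis acid without touching the C4' methyl ether or the C3=C4 bond. The silyl group is simply the one that the ring-forming step leaves on C6.

**Ring C.** Ring C of 21 is opened at the O2–C3 bond, which leads to the ortho-alkynyl methyl benzoate 20. There C3 and C4 are the two carbons of a hept-1-ynyl group on the future C4a, and C1 is the ester carbon. Cutting here, and not at C1–O2 or C4–C4a, means that ring C costs no carbon–carbon bond. The forward reaction only has to bring the ester carbonyl oxygen onto the far alkyne carbon in a 6-endo closure and shed the ester methyl group.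

**Ring A.** Ring A of 20 is cut at C8–C8a and C4a–C5. C5, C6, C7 and C8 then belong to diene 12, with the silyloxy group on the future C6 and the aryloxy group on the future C8. C8a and C4a become the ester-bearing triple bond of diynoate 18, and the link between the two is the bridged adduct 19. These two bonds are chosen because every substituent of ring A then sits on one of two simple partners, and because the C8 oxygen is an enol ether oxygen of the diene, so neither aromatic ring has to accept an oxygen by coupling. The forward reaction needs a cycloaddition in one orientation and at one of the two triple bonds of 18, followed by cycloreversion that releases the two-carbon bridge.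

**The diene.** Diene 12 is the O-silylated kinetic enolate 11 of the vinylogous aryl ester 10. Cutting the enone C3–O bond of 10 gives phenol 7 and chloroenone 9, which is the vinylogous acid chloride of dione 8. Cutting the vinyl–oxygen bond and not the aryl–oxygen bond turns a hindered diaryl ether synthesis into an addition–elimination on an sp2 carbon activated by a carbonyl group. The forward steps need O-attack by a hindered phenoxide and deprotonation at the alpha-prime carbon, not the gamma carbon.

**Ring B.** Phenol 7 has the pentyl group and the two meta oxygens of 1, plus the C1' oxygen between the pentyl group and one of those oxygens. That oxygen is traced to a formyl group: formate 6 comes from aldehyde 5 by oxidative migration of the aryl group from carbon to oxygen. Aldehyde 5 comes from 4 by O-benzylation, 4 from 3 by methylation of the hydroxyl para to the formyl group, and 3 from 1 by formylation through iminium salt 2. The formyl group fixes the position of the new oxygen, distinguishes the two hydroxyls of 1 (one becomes hydrogen-bonded, the other not), and is finally converted into the oxygen itself.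

**The diynoate.** Diynoate 18 is cut at C1–C2 (the ester carbon added to diynyl anion 17) and at C5–C6 (the pentyl group of 14 added to silyl diynide 15). Both anions come from the four-carbon unit 13 by removing its two silyl groups one after the other, with 16 in between. A cross-coupling that joins two alkyne halves at the central C3–C4 bond was considered and set aside, because the amine base such couplings need adds to a conjugated ynoate. Starting from a preformed diyne avoids that.

## Alternatives that were turned down

Alternative 1: Ring B is made last, on a finished isocoumarin, by cutting C2'–C3' and C4'–C5'.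
- Key step: cyclobutenone A2 is a 4-aryloxy-3-pentylcyclobutenone whose aryl group is the isocoumarin, and it is heated with methoxyacetylene A3. Ring opening to a vinylketene, [2+2] addition of A3, opening of the new four-membered ring and six-electron closure should give phenol A1, one debenzylation from 23.
- For: ring B is formed with the C2' hydroxyl free and the C4' methoxy in place, the polarity of A3 fixes the orientation, and the end game is a single step. On these points it is stronger than the chosen route, which must differentiate the two hydroxyls of 1 and needs three steps after its key step.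
- Against: A2 has to come from the 8-hydroxyisocoumarin A4 by way of an aryloxyketene and its [2+2] addition to an unactivated terminal alkyne, a reaction class that competes poorly with ketene dimerisation. A4 itself needs rings A and C with the C6 and C8 oxygens differentiated, which is most of the work of the chosen route. A3 is volatile, is not an article of commerce and must be made and handled cold.
- Comparison: two uncertain steps fall late, on the most advanced material. The chosen route has one uncertain step between two simple fragments and takes the ring-B skeleton from 1.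

Alternative 2: Ring A is built on a preformed ring C by cutting C4a–C5 and C6–C7.
- Key step: the pyranopyrandione A6 is assembled from hydroxypyranone A8, a malonyl unit and phenol 7. Its aryloxy-bearing 2-pyranone half reacts with ketene bis(trimethylsilyl) acetal A7, and the bridged adduct decarboxylates and loses one silyloxy group to give A5.
- For: ring C and its pentyl chain are present from the start, so there is no alkyne and no lactonisation, and only desilylation and debenzylation follow. It uses the same phenol 7 and would be the shortest of the four routes, which is a real advantage over the chosen one.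
- Against: A6 has two 2-pyranone dienes and several electrophilic carbons. The nucleophilic carbon of A7 must bond to the ring-fusion carbon (future C4a), whereas conjugate addition at the aryloxy-bearing carbon (future C8) would expel the phenoxide of 7 and destroy the ether. A6 must itself be made by displacing a leaving group at that carbon with the hindered phenoxide of 7 on a base-sensitive bis-lactone, and A7 is moisture-sensitive and must be prepared.
- Comparison: the chosen route is about four steps longer. In return 12 has a single diene, both oxygen substituents polarise it the same way, and its aryloxy group sits on an enol ether with no nucleophile present to displace it.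

Alternative 3: Ring B is grown from a 4-pyranone attached through the future ether oxygen, by cutting C1'–C6'.
- Key step: pyranone ether A10 is made from A4 and bromomethylpyranone A12 and is opened by aqueous hydroxide to triketone A11. Its aryloxy-bearing methylene (C1') adds to the pentyl ketone (C6'), dehydration aromatises ring B to A9, and acid recloses ring C.
- For: it resembles polyketide assembly, uses cheap reagents and no high temperature, and forms the ether oxygen by simple O-alkylation. In reagent cost and in needing no ring-B protecting group it is at least as good as the chosen route.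
- Against: hydroxide also opens the lactone, freeing a ketone whose benzylic methylene (C4) can enter aldol reactions with the triketone. A11 can also close the other way (the alpha-methylene of the pentyl chain onto the ketone next to the aryloxymethyl group), cleave by retro-Claisen reaction or reclose to the pyranone. A9 has two free hydroxyls on ring B, of which only the one on C4' may be methylated. A4 and A12 each take several steps.
- Comparison: more steps and three selectivity questions. In the chosen route the substitution of ring B comes from 1, and the C2'/C4' distinction is settled by a hydrogen bond in 3.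

Key step: step 10

## Route

Remark on the chemistry: 23 has no stereogenic element. Adduct 19 is the only chiral compound of the route; it forms as a racemate and loses both stereocentres on aromatisation, so no step needs stereocontrol.

Step 1
Reactants: 1 olivetol (5-pentylbenzene-1,3-diol)
Product: 3 2,4-dihydroxy-6-pentylbenzaldehyde, via aryl iminium chloride 2 (not isolated)
Conditions: POCl3 (1.2 equiv), DMF, 0 °C → rt; then H2O, 50 °C
Reagents that add atoms: N,N-dimethylformamide, CN(C)C=O (formyl carbon); water, O (aldehyde oxygen)
Why: Vilsmeier–Haack formylation: the chloroiminium ion should attack the resorcinol at C4, para to one hydroxyl and ortho to the other (attack para to a hydroxyl is favoured over attack at the carbon flanked by both hydroxyls, as in the formylation of other 5-alkylresorcinols), and water hydrolyses iminium salt 2 to the aldehyde.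

Step 2
Reactants: 3 2,4-dihydroxy-6-pentylbenzaldehyde
Product: 4 2-hydroxy-4-methoxy-6-pentylbenzaldehyde
Conditions: MeI (1.1 equiv), K2CO3 (1.1 equiv), acetone, rt
Reagents that add atoms: iodomethane, CI
Why: Williamson ether synthesis with site control: the 2-hydroxyl is held in a hydrogen bond to the formyl oxygen and is the less acidic one, so one equivalent of base and MeI should methylate the 4-hydroxyl, para to the formyl group.

Step 3
Reactants: 4 2-hydroxy-4-methoxy-6-pentylbenzaldehyde
Product: 5 2-(benzyloxy)-4-methoxy-6-pentylbenzaldehyde
Conditions: BnBr, K2CO3, DMF, 60 °C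
Reagents that add atoms: benzyl bromide, BrCc1ccccc1
Why: Williamson benzylation of the remaining chelated phenol under more forcing conditions; there is no other nucleophilic site.

Step 4
Reactants: 5 2-(benzyloxy)-4-methoxy-6-pentylbenzaldehyde
Product: 7 2-(benzyloxy)-4-methoxy-6-pentylphenol, via aryl formate 6 (not isolated)
Conditions: mCPBA, CH2Cl2, 0 °C → rt; aq. Na2S2O3/NaHCO3 wash; then K2CO3 (cat.), MeOH, rt, Ar
Reagents that add atoms: 3-chloroperoxybenzoic acid, OOC(=O)c1cccc(Cl)c1
Why: Baeyer–Villiger (Dakin-type) oxidation: in the Criegee intermediate the electron-rich 2,4-dialkoxy-6-alkylaryl group should migrate in preference to hydride, giving formate 6, which catalytic methanolysis cleaves. The peracid is destroyed before the oxidation-prone phenol is set free.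

Step 5
Reactants: 8 cyclohexane-1,3-dione
Product: 9 3-chlorocyclohex-2-en-1-one
Conditions: (COCl)2, DMF (cat.), CH2Cl2, 0 °C → rt
Reagents that add atoms: oxalyl chloride, ClC(=O)C(=O)Cl
Why: The enol of the 1,3-dione behaves as a vinylogous carboxylic acid, and the Vilsmeier-type chloroiminium catalyst converts it into the vinylogous acid chloride with loss of CO, CO2 and HCl.

Step 6
Reactants: 7 2-(benzyloxy)-4-methoxy-6-pentylphenol; 9 3-chlorocyclohex-2-en-1-one
Product: 10 3-[2-(benzyloxy)-4-methoxy-6-pentylphenoxy]cyclohex-2-en-1-one
Conditions: Cs2CO3, MeCN, 60 °C, Ar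
Reagents that add atoms: none
Why: Vinylogous acyl substitution (conjugate addition–elimination): the phenoxide adds at C3 of the chloroenone and chloride leaves. The ortho and para positions of the phenoxide are all substituted, so only O-attack is possible, and the flat sp2 electrophile tolerates the two ortho substituents.

Step 7
Reactants: 10 3-[2-(benzyloxy)-4-methoxy-6-pentylphenoxy]cyclohex-2-en-1-one
Product: 12 1-[2-(benzyloxy)-4-methoxy-6-pentylphenoxy]-3-(tert-butyldimethylsilyloxy)cyclohexa-1,3-diene, via lithium dienolate 11 (not isolated)
Conditions: LiN(iPr)2 (1.1 equiv), THF, −78 °C; then TBSCl, DMPU, −78 → 0 °C; non-aqueous work-up, filtration through Et3N-treated silica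
Reagents that add atoms: tert-butyldimethylsilyl chloride, CC(C)(C)[Si](C)(C)Cl
Why: Kinetic deprotonation of a 3-alkoxy- or 3-aryloxy-enone by a lithium amide occurs at C6 (alpha-prime), as in Stork–Danheiser chemistry, giving cross-conjugated enolate 11, and O-silylation in the presence of DMPU gives the 2-silyloxy diene. The benzyl ether should not be metalated at −78 °C.

Step 8
Reactants: 13 1,4-bis(trimethylsilyl)buta-1,3-diyne; 14 1-iodopentane
Product: 16 trimethyl(nona-1,3-diyn-1-yl)silane, via lithium silylbutadiynide 15 (not isolated)
Conditions: MeLi·LiBr (1.0 equiv), THF, rt; then 14, DMPU, −78 °C → rt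
Reagents that add atoms: none
Why: MeLi·LiBr cleaves one C(sp)–Si bond of the bis-silyl diyne (the anion formed resists a second cleavage), and the diynide is alkylated by the primary iodide in an SN2 reaction that the dipolar cosolvent promotes.

Step 9
Reactants: 16 trimethyl(nona-1,3-diyn-1-yl)silane
Product: 18 methyl deca-2,4-diynoate, via lithium nonadiynide 17 (not isolated)
Conditions: MeLi·LiBr (1.05 equiv), THF, rt; then cannulated into ClCO2Me (2 equiv), THF, −78 °C
Reagents that add atoms: methyl chloroformate, COC(=O)Cl
Why: The same Si–C(sp) cleavage on the neutral silyl diyne gives diynyllithium 17, which is acylated by the chloroformate. Adding the anion to an excess of cold chloroformate keeps it from attacking the product ester.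

Step 10
Reactants: 12 1-[2-(benzyloxy)-4-methoxy-6-pentylphenoxy]-3-(tert-butyldimethylsilyloxy)cyclohexa-1,3-diene; 18 methyl deca-2,4-diynoate
Product: 20 methyl 2-[2-(benzyloxy)-4-methoxy-6-pentylphenoxy]-4-(tert-butyldimethylsilyloxy)-6-(hept-1-yn-1-yl)benzoate, via bicyclo[2.2.2]octadiene adduct 19 (not isolated)
Conditions: 18 (1.5 equiv), BHT (cat.), PhMe, sealed tube, 110 °C, then 160 °C
Reagents that add atoms: none
Why: The diene, whose HOMO is raised by the aryloxy and silyloxy groups, and the ester-conjugated C2≡C3 bond of 18 should combine in a normal-electron-demand, concerted but asynchronous [4+2] cycloaddition: the unsubstituted diene terminus next to the silyloxy carbon (future C5) bonds first to the beta carbon of the ynoate (future C4a), and the aryloxy-bearing terminus (future C8) bonds to the alpha carbon (future C8a). The bicyclo[2.2.2]octa-2,5-diene 19 then undergoes a thermal retro-[4+2] reaction at the higher temperature, expelling its CH2–CH2 bridge as ethene and leaving the benzene ring of 20; the closest known reaction is the Alder–Rickert synthesis of 2-alkoxy-4-silyloxybenzoates from 1-alkoxy-3-silyloxycyclohexa-1,3-dienes and 2-alkynoates. Ring A is thus closed by an intermolecular cycloaddition that is suprafacial on both partners and is aromatised by cycloreversion, not by elimination, so every substituent of the diene, the aryloxy group included, is kept. No stereocentre remains in 20; the two bridgehead centres of 19 form as a racemic pair and are erased with the loss of ethene. The regiochemistry needed (aryloxy ortho and silyloxy para to the ester) follows because both oxygen donors put the largest HOMO coefficient on the same diene terminus and the ester puts the largest LUMO coefficient on C3 of 18. The site selectivity needed (C2≡C3, not C4≡C5) follows because only that triple bond carries the ester directly, while C4≡C5 is less polarised and shielded by the pentyl chain; the aryl alkyne of 20 is not a dienophile under these conditions. The excess of 18, the radical inhibitor and the staged heating are meant to let the cycloaddition run before [1,5]-hydrogen shifts of 12 or oligomerisation of 18 set in.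

Step 11
Reactants: 20 methyl 2-[2-(benzyloxy)-4-methoxy-6-pentylphenoxy]-4-(tert-butyldimethylsilyloxy)-6-(hept-1-yn-1-yl)benzoate
Product: 21 8-[2-(benzyloxy)-4-methoxy-6-pentylphenoxy]-6-(tert-butyldimethylsilyloxy)-3-pentyl-1H-isochromen-1-one
Conditions: AuCl3 (5 mol%), CF3CO2H (2 equiv), ClCH2CH2Cl, 60 °C
Reagents that add atoms: none
Why: Activation of the alkyne by AuCl3 lets the ester carbonyl oxygen add to the pentyl-bearing alkyne carbon in a 6-endo-dig closure (the 5-exo mode would place positive charge next to the electron-poor benzoate ring), as in the known cyclisation of ortho-alkynylbenzoate esters to isocoumarins. Trifluoroacetate removes the methyl group from the 1-methoxyisochromenylium ion and the acid protonates the C4–Au bond.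

Step 12
Reactants: 21 8-[2-(benzyloxy)-4-methoxy-6-pentylphenoxy]-6-(tert-butyldimethylsilyloxy)-3-pentyl-1H-isochromen-1-one
Product: 22 8-[2-(benzyloxy)-4-methoxy-6-pentylphenoxy]-6-hydroxy-3-pentyl-1H-isochromen-1-one
Conditions: Bu4NF (1.1 equiv), AcOH (1.2 equiv), THF, 0 °C
Reagents that add atoms: none
Why: Fluoride cleavage of an aryl silyl ether; acetic acid buffers the phenoxide and fluoride so that the enol lactone is not opened.

Step 13
Reactants: 22 8-[2-(benzyloxy)-4-methoxy-6-pentylphenoxy]-6-hydroxy-3-pentyl-1H-isochromen-1-one
Product: 23 6-hydroxy-8-(2-hydroxy-4-methoxy-6-pentylphenoxy)-3-pentyl-1H-isochromen-1-one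
Conditions: BCl3 (3 equiv), C6HMe5 (3 equiv), CH2Cl2, −78 °C; then aq. NaHCO3
Reagents that add atoms: none
Why: Lewis-acid debenzylation: BCl3 ionises the benzyl–oxygen bond at −78 °C and pentamethylbenzene traps the benzyl cation, a known method that leaves aryl methyl ethers, diaryl ethers, lactones and C=C bonds untouched. Hydrogenolysis is avoided because of the C3=C4 bond.

## Compound list

1 | olivetol (5-pentylbenzene-1,3-diol) | CCCCCc1cc(O)cc(O)c1 | starting material
2 | N-[(2,4-dihydroxy-6-pentylphenyl)methylidene]-N-methylmethanaminium chloride | CCCCCc1cc(O)cc(O)c1C=[N+](C)C.[Cl-] | intermediate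
3 | 2,4-dihydroxy-6-pentylbenzaldehyde | CCCCCc1cc(O)cc(O)c1C=O | intermediate
4 | 2-hydroxy-4-methoxy-6-pentylbenzaldehyde | CCCCCc1cc(OC)cc(O)c1C=O | intermediate
5 | 2-(benzyloxy)-4-methoxy-6-pentylbenzaldehyde | CCCCCc1cc(OC)cc(OCc2ccccc2)c1C=O | intermediate
6 | 2-(benzyloxy)-4-methoxy-6-pentylphenyl formate | CCCCCc1cc(OC)cc(OCc2ccccc2)c1OC=O | intermediate
7 | 2-(benzyloxy)-4-methoxy-6-pentylphenol | CCCCCc1cc(OC)cc(OCc2ccccc2)c1O | intermediate
8 | cyclohexane-1,3-dione | O=C1CCCC(=O)C1 | starting material
9 | 3-chlorocyclohex-2-en-1-one | O=C1C=C(Cl)CCC1 | intermediate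
10 | 3-[2-(benzyloxy)-4-methoxy-6-pentylphenoxy]cyclohex-2-en-1-one | CCCCCc1cc(OC)cc(OCc2ccccc2)c1OC1=CC(=O)CCC1 | intermediate
11 | lithium 5-[2-(benzyloxy)-4-methoxy-6-pentylphenoxy]cyclohexa-1,5-dien-1-olate | [Li+].[O-]C1=CCCC(Oc2c(OCc3ccccc3)cc(OC)cc2CCCCC)=C1 | intermediate
12 | 1-[2-(benzyloxy)-4-methoxy-6-pentylphenoxy]-3-(tert-butyldimethylsilyloxy)cyclohexa-1,3-diene | CC(C)(C)[Si](C)(C)OC1=CCCC(Oc2c(OCc3ccccc3)cc(OC)cc2CCCCC)=C1 | intermediate
13 | 1,4-bis(trimethylsilyl)buta-1,3-diyne | C[Si](C)(C)C#CC#C[Si](C)(C)C | starting material
14 | 1-iodopentane | CCCCCI | starting material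
15 | lithium 4-(trimethylsilyl)buta-1,3-diyn-1-ide | [Li+].[C-]#CC#C[Si](C)(C)C | intermediate
16 | trimethyl(nona-1,3-diyn-1-yl)silane | CCCCCC#CC#C[Si](C)(C)C | intermediate
17 | lithium nona-1,3-diyn-1-ide | [Li+].[C-]#CC#CCCCCC | intermediate
18 | methyl deca-2,4-diynoate | CCCCCC#CC#CC(=O)OC | intermediate
19 | methyl 1-[2-(benzyloxy)-4-methoxy-6-pentylphenoxy]-5-(tert-butyldimethylsilyloxy)-3-(hept-1-yn-1-yl)bicyclo[2.2.2]octa-2,5-diene-2-carboxylate (racemic) | COC(=O)C1=C(C#CCCCCC)C2CCC1(Oc1c(OCc3ccccc3)cc(OC)cc1CCCCC)C=C2O[Si](C)(C)C(C)(C)C | intermediate
20 | methyl 2-[2-(benzyloxy)-4-methoxy-6-pentylphenoxy]-4-(tert-butyldimethylsilyloxy)-6-(hept-1-yn-1-yl)benzoate | CCCCCC#Cc1cc(O[Si](C)(C)C(C)(C)C)cc(Oc2c(OCc3ccccc3)cc(OC)cc2CCCCC)c1C(=O)OC | intermediate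
21 | 8-[2-(benzyloxy)-4-methoxy-6-pentylphenoxy]-6-(tert-butyldimethylsilyloxy)-3-pentyl-1H-isochromen-1-one | CCCCCc1cc2cc(O[Si](C)(C)C(C)(C)C)cc(Oc3c(OCc4ccccc4)cc(OC)cc3CCCCC)c2c(=O)o1 | intermediate
22 | 8-[2-(benzyloxy)-4-methoxy-6-pentylphenoxy]-6-hydroxy-3-pentyl-1H-isochromen-1-one | CCCCCc1cc2cc(O)cc(Oc3c(OCc4ccccc4)cc(OC)cc3CCCCC)c2c(=O)o1 | intermediate
23 | 6-hydroxy-8-(2-hydroxy-4-methoxy-6-pentylphenoxy)-3-pentyl-1H-isochromen-1-one | CCCCCc1cc2cc(O)cc(Oc3c(O)cc(OC)cc3CCCCC)c2c(=O)o1 | target

## Step count and risks

Total: 13 steps. Longest linear sequence: 10 steps (steps 1–4, 6, 7, 10–13). Step 5 and steps 8–9 are side branches.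

**Step 10 (key step).** The bulky, only moderately donating aryloxy group sits on the diene terminus that must bond to the ester-bearing carbon. The most likely failure is a slow cycloaddition, so that oligomerisation of 18 and [1,5]-hydrogen shifts in 12, which scramble the oxygen pattern, take over before 19 forms. The fallback keeps the ring construction but uses a smaller, more electrophilic dienophile and attaches the alkyne afterwards. It sets out from 12 and returns at 20. The dienophile methyl 3-bromoprop-2-ynoate F1 is made from methyl propiolate with NBS and AgNO3 (cat.) in acetone and is heated with 12 in PhMe at 80–110 °C. The bromo adduct methyl 1-[2-(benzyloxy)-4-methoxy-6-pentylphenoxy]-3-bromo-5-(tert-butyldimethylsilyloxy)bicyclo[2.2.2]octa-2,5-diene-2-carboxylate F2 should form as a racemate and lose ethene to give the aryl bromide methyl 2-[2-(benzyloxy)-4-methoxy-6-pentylphenoxy]-6-bromo-4-(tert-butyldimethylsilyloxy)benzoate F3 with the same substitution pattern as 20. Sonogashira coupling of F3 with commercial hept-1-yne (PdCl2(PPh3)2, CuI, Et3N, 60 °C) then gives 20.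

**Step 7.** The likely failures are incomplete O-silylation of the lithium enolate by the hindered silyl chloride and hydrolysis of the silyl dienol ether back to 10 during isolation. The fallback does not isolate a diene and changes the silyl group. It sets out from 10 and returns at 22. Enolate 11 is formed as in step 7 and quenched with Me3SiCl. Volatiles are removed, the residue is taken up in pentane and filtered, and the crude 1-[2-(benzyloxy)-4-methoxy-6-pentylphenoxy]-3-(trimethylsilyloxy)cyclohexa-1,3-diene F4 is heated at once with 18 as in step 10. The trimethylsilyl analogue of the adduct, racemic methyl 1-[2-(benzyloxy)-4-methoxy-6-pentylphenoxy]-3-(hept-1-yn-1-yl)-5-(trimethylsilyloxy)bicyclo[2.2.2]octa-2,5-diene-2-carboxylate F5 should lose ethene to give methyl 2-[2-(benzyloxy)-4-methoxy-6-pentylphenoxy]-6-(hept-1-yn-1-yl)-4-(trimethylsilyloxy)benzoate F6 in the same way. Work-up of F6 with dilute HCl in THF then gives the free phenol methyl 2-[2-(benzyloxy)-4-methoxy-6-pentylphenoxy]-6-(hept-1-yn-1-yl)-4-hydroxybenzoate F7 without a separate step. Cyclisation of F7 under the conditions of step 11 gives 22 directly, which also saves step 12.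

**Step 11.** The likely failures are slow removal of the methyl group from the cyclic oxocarbenium ion, so that traces of water divert it to ester-assisted alkyne hydration, and partial 5-exo closure. The fallback is a halocyclisation followed by reduction. It sets out from 20 and returns at 21. I2 and NaHCO3 in MeCN at rt should give, by iodonium-triggered 6-endo closure with loss of the methyl group as iodomethane, the iodolactone 8-[2-(benzyloxy)-4-methoxy-6-pentylphenoxy]-6-(tert-butyldimethylsilyloxy)-4-iodo-3-pentyl-1H-isochromen-1-one F8 as the only new compound. Hydrodeiodination of F8 with Pd(OAc)2, PPh3, HCO2H and Et3N in DMF at 60 °C gives 21. Iodination of the electron-rich ring B would have to be watched and limited by using the mild I2/NaHCO3 system.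

**Step 8.** The likely failures are slow SN2 alkylation of the delocalised, weakly nucleophilic diynide and partial removal of both silyl groups, which gives mixtures. The fallback builds the diyne by CuCl-catalysed alkyne–bromoalkyne coupling. It sets out from 14 and returns at 17. Treating 14 with LiC≡CH·H2NCH2CH2NH2 in DMSO gives hept-1-yne F9 as a volatile liquid that can also be bought. Cadiot–Chodkiewicz coupling of F9 with (bromoethynyl)triisopropylsilane (CuCl cat., NH2OH·HCl, aq. n-BuNH2, 0 °C) gives triisopropyl(nona-1,3-diyn-1-yl)silane F10 as the unsymmetrical diyne. Bu4NF in THF then frees nona-1,3-diyne F11 from F10, and n-BuLi in THF at −78 °C converts F11 into 17, which is acylated as in step 9.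

## Further compounds

F1 | step 10 | methyl 3-bromoprop-2-ynoate | COC(=O)C#CBr
F2 | step 10 | methyl 1-[2-(benzyloxy)-4-methoxy-6-pentylphenoxy]-3-bromo-5-(tert-butyldimethylsilyloxy)bicyclo[2.2.2]octa-2,5-diene-2-carboxylate | COC(=O)C1=C(Br)C2CCC1(Oc1c(OCc3ccccc3)cc(OC)cc1CCCCC)C=C2O[Si](C)(C)C(C)(C)C
F3 | step 10 | methyl 2-[2-(benzyloxy)-4-methoxy-6-pentylphenoxy]-6-bromo-4-(tert-butyldimethylsilyloxy)benzoate | COC(=O)c1c(Br)cc(O[Si](C)(C)C(C)(C)C)cc1Oc1c(OCc2ccccc2)cc(OC)cc1CCCCC
F4 | step 7 | 1-[2-(benzyloxy)-4-methoxy-6-pentylphenoxy]-3-(trimethylsilyloxy)cyclohexa-1,3-diene | C[Si](C)(C)OC1=CCCC(Oc2c(OCc3ccccc3)cc(OC)cc2CCCCC)=C1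
F5 | step 7 | methyl 1-[2-(benzyloxy)-4-methoxy-6-pentylphenoxy]-3-(hept-1-yn-1-yl)-5-(trimethylsilyloxy)bicyclo[2.2.2]octa-2,5-diene-2-carboxylate | COC(=O)C1=C(C#CCCCCC)C2CCC1(Oc1c(OCc3ccccc3)cc(OC)cc1CCCCC)C=C2O[Si](C)(C)C
F6 | step 7 | methyl 2-[2-(benzyloxy)-4-methoxy-6-pentylphenoxy]-6-(hept-1-yn-1-yl)-4-(trimethylsilyloxy)benzoate | CCCCCC#Cc1cc(O[Si](C)(C)C)cc(Oc2c(OCc3ccccc3)cc(OC)cc2CCCCC)c1C(=O)OC
F7 | step 7 | methyl 2-[2-(benzyloxy)-4-methoxy-6-pentylphenoxy]-6-(hept-1-yn-1-yl)-4-hydroxybenzoate | CCCCCC#Cc1cc(O)cc(Oc2c(OCc3ccccc3)cc(OC)cc2CCCCC)c1C(=O)OC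
F8 | step 11 | 8-[2-(benzyloxy)-4-methoxy-6-pentylphenoxy]-6-(tert-butyldimethylsilyloxy)-4-iodo-3-pentyl-1H-isochromen-1-one | CCCCCc1oc(=O)c2c(Oc3c(OCc4ccccc4)cc(OC)cc3CCCCC)cc(O[Si](C)(C)C(C)(C)C)cc2c1I
F9 | step 8 | hept-1-yne | CCCCCC#C
F10 | step 8 | triisopropyl(nona-1,3-diyn-1-yl)silane | CCCCCC#CC#C[Si](C(C)C)(C(C)C)C(C)C
F11 | step 8 | nona-1,3-diyne | CCCCCC#CC#C
A1 | alternative 1 | 6-(benzyloxy)-8-(2-hydroxy-4-methoxy-6-pentylphenoxy)-3-pentyl-1H-isochromen-1-one | CCCCCc1cc2cc(OCc3ccccc3)cc(Oc3c(O)cc(OC)cc3CCCCC)c2c(=O)o1
A2 | alternative 1 | 4-{[6-(benzyloxy)-1-oxo-3-pentyl-1H-isochromen-8-yl]oxy}-3-pentylcyclobut-2-en-1-one | CCCCCC1=CC(=O)C1Oc1cc(OCc2ccccc2)cc2cc(CCCCC)oc(=O)c12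
A3 | alternative 1 | methoxyacetylene (methoxyethyne) | COC#C
A4 | alternative 1 | 6-(benzyloxy)-8-hydroxy-3-pentyl-1H-isochromen-1-one | CCCCCc1cc2cc(OCc3ccccc3)cc(O)c2c(=O)o1
A5 | alternative 2 | 8-[2-(benzyloxy)-4-methoxy-6-pentylphenoxy]-3-pentyl-6-(trimethylsilyloxy)-1H-isochromen-1-one | CCCCCc1cc2cc(O[Si](C)(C)C)cc(Oc3c(OCc4ccccc4)cc(OC)cc3CCCCC)c2c(=O)o1
A6 | alternative 2 | 4-[2-(benzyloxy)-4-methoxy-6-pentylphenoxy]-7-pentyl-2H,5H-pyrano[4,3-b]pyran-2,5-dione | CCCCCc1cc2oc(=O)cc(Oc3c(OCc4ccccc4)cc(OC)cc3CCCCC)c2c(=O)o1
A7 | alternative 2 | ketene bis(trimethylsilyl) acetal (1,1-bis(trimethylsilyloxy)ethene) | C=C(O[Si](C)(C)C)O[Si](C)(C)C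
A8 | alternative 2 | 4-hydroxy-6-pentyl-2H-pyran-2-one | CCCCCc1cc(O)cc(=O)o1
A9 | alternative 3 | 6-(benzyloxy)-8-(2,4-dihydroxy-6-pentylphenoxy)-3-pentyl-1H-isochromen-1-one | CCCCCc1cc2cc(OCc3ccccc3)cc(Oc3c(O)cc(O)cc3CCCCC)c2c(=O)o1
A10 | alternative 3 | 6-(benzyloxy)-8-[(4-oxo-6-pentyl-4H-pyran-2-yl)methoxy]-3-pentyl-1H-isochromen-1-one | CCCCCc1cc(=O)cc(COc2cc(OCc3ccccc3)cc3cc(CCCCC)oc(=O)c23)o1
A11 | alternative 3 | 6-(benzyloxy)-3-pentyl-8-[(2,4,6-trioxoundecyl)oxy]-1H-isochromen-1-one (drawn with ring C closed) | CCCCCC(=O)CC(=O)CC(=O)COc1cc(OCc2ccccc2)cc2cc(CCCCC)oc(=O)c12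
A12 | alternative 3 | 2-(bromomethyl)-6-pentyl-4H-pyran-4-one | CCCCCc1cc(=O)cc(CBr)o1
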